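**Retrosynthetic overview**

1. The acid comes from tert-butyl ester 37; the C12–C13 bond is made by Negishi coupling of the C12 alkylzinc (from iodide 28) with the (E)-iodo-enoate 35, which fixes the 13Z geometry.
2. The C7=C8 enone (27) comes from Saegusa–Ito dehydrogenation of the saturated trans-decalin-6-one (22, oxidised at C12 to 24 first).
3. 22 comes from the cis-fused hydroazulene (bicyclo[5.3.0]decane) hydroxy mesylate 20 by a pinacol-type [1,2]-shift of the ring-fusion carbon C10 from C6 to C5: the seven-membered ring becomes ring A and the cyclopentane becomes ring B. The feature used is the C6 ketone next to the C5 methine that links the quaternary carbons C4 and C10 (C5–C10 is the bond made; C10, being quaternary, migrates well).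
4. The seven-membered ring is closed at C5–C6 by SmI2 pinacol coupling of keto-aldehyde 18. Ring order: cyclopentane (purchased) → seven-membered ring (step 10) → rings A and B together (step 12).
5. C9 and C10 are set on the cyclopentanone by Cu-catalysed asymmetric conjugate addition to 2-methylcyclopent-2-enone and anti alkylation of the enolate with allylic bromide 7.

Key step: step 12

Remark: atoms keep the labdane numbers of the target throughout (C1–C10 decalin, C4 gem-dimethyl, C11–C16 side chain, C17 on C8, C20 on C10); compounds 1, 3, 4, 8 and 29 are assumed to be commercial. The CIP letter at C9 changes from S (10–13) to R (from 14 on) only because the priorities change, not the geometry.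

**Route**

Step 1
Reactants: 1 dimethyl(phenyl)(vinyl)silane
Product: 2 (2-bromoethyl)dimethyl(phenyl)silane
Conditions: HBr (gas), dibenzoyl peroxide (cat.), pentane, 0 °C
Reagents that add atoms: hydrogen bromide, Br
Why: Radical-chain anti-Markovnikov hydrobromination, in which the bromine atom adds to the terminal carbon to give the α-silyl radical, so bromine ends on the carbon remote from silicon; no stereocentre is formed.

Step 2
Reactants: 3 methyl isobutyrate; 4 acrolein
Product: 6 methyl 3-hydroxy-2,2-dimethylpent-4-enoate (racemic), via lithium enolate 5 (not isolated)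
Conditions: LDA, THF, −78 °C; then 4, −78 °C; H2O
Reagents that add atoms: none
Why: Aldol-type 1,2-addition of a lithium ester enolate to an enal at low temperature; the carbinol centre is racemic and is erased in step 3.

Step 3
Reactants: 6 methyl 3-hydroxy-2,2-dimethylpent-4-enoate
Product: 7 methyl (E)-5-bromo-2,2-dimethylpent-3-enoate
Conditions: PBr3 (0.4 equiv), Et2O, 0 °C → rt
Reagents that add atoms: phosphorus tribromide, BrP(Br)Br
Why: Bromination with allylic transposition (SN2′ and equilibration of allylic bromides) should drain to the primary bromide because a secondary bromide next to the quaternary carbon is disfavoured, and the E alkene is the thermodynamic isomer.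

Step 4
Reactants: 8 2-methylcyclopent-2-en-1-one; 2 (2-bromoethyl)dimethyl(phenyl)silane; 7 methyl (E)-5-bromo-2,2-dimethylpent-3-enoate
Product: 11 methyl (3E)-5-{(1S,2S)-2-[2-(dimethylphenylsilyl)ethyl]-1-methyl-5-oxocyclopentyl}-2,2-dimethylpent-3-enoate, via Grignard reagent 9 (not isolated), via magnesium enolate 10 (not isolated)
Conditions: 2, Mg, Et2O, reflux; then 8, Cu(OTf)2 (5 mol%), chiral hydroxyalkyl imidazolinium salt (N-heterocyclic carbene precursor, 6 mol%, the enantiomer that gives the 3S enolate), Et2O, −10 °C; then 7, DMPU, THF, −10 °C → rt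
Reagents that add atoms: none
Why: Copper-catalysed asymmetric conjugate addition of a Grignard reagent to an α-substituted cyclic enone followed by C-alkylation of the regiodefined magnesium enolate (three-component coupling): the ligand sets C9, and the allylic bromide then enters anti to the new C9 substituent, so C20 and C11 end up cis on the quaternary C10.

Step 5
Reactants: 11 unsaturated keto ester
Product: 12 methyl 5-{(1S,2S)-2-[2-(dimethylphenylsilyl)ethyl]-1-methyl-5-oxocyclopentyl}-2,2-dimethylpentanoate
Conditions: H2 (1 atm), Pd/C, EtOAc, rt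
Reagents that add atoms: none
Why: Heterogeneous hydrogenation of the disubstituted alkene, to which ketone, hindered ester and arylsilane are inert; no stereocentre is touched.

Step 6
Reactants: 12 saturated keto ester
Product: 14 methyl 5-{(1S,5R)-5-[2-(dimethylphenylsilyl)ethyl]-1-methyl-2-oxocyclopent-3-en-1-yl}-2,2-dimethylpentanoate, via TMS enol ether 13 (not isolated)
Conditions: LDA, TMSCl, THF, −78 °C; then Pd(OAc)2 (10 mol%), O2 (1 atm), DMSO, rt
Reagents that add atoms: none
Why: Saegusa–Ito dehydrogenation, in which C7 is the only enolisable position (C10 is quaternary and the ester has no α-hydrogen), so the enone can only form as C7=C8.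

Step 7
Reactants: 14 cyclopentenone
Product: 16 methyl 5-{(1S,2R,3S)-2-[2-(dimethylphenylsilyl)ethyl]-1,3-dimethyl-5-oxocyclopentyl}-2,2-dimethylpentanoate, via lithium enolate 15 (not isolated)
Conditions: Me2CuLi, Et2O, −78 → −20 °C; then H2O
Reagents that add atoms: lithium dimethylcuprate, [Li+].C[Cu-]C
Why: Cuprate 1,4-addition brings in C17 anti to the neighbouring C9 substituent; the C8 centre is of no consequence because C8 becomes sp2 again in step 14.

Step 8
Reactants: 16 keto ester
Product: 17 5-{(1S,2R,3S)-2-[2-(dimethylphenylsilyl)ethyl]-5-hydroxy-1,3-dimethylcyclopentyl}-2,2-dimethylpentan-1-ol (both C6 epimers)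
Conditions: LiAlH4, THF, 0 °C → rt; then H2O, aq. NaOH
Reagents that add atoms: none
Why: Hydride reduction of ester and ketone adjusts the oxidation level of C5; the uncontrolled carbinol centre at C6 is removed again in step 9.

Step 9
Reactants: 17 diol
Product: 18 5-{(1S,2R,3S)-2-[2-(dimethylphenylsilyl)ethyl]-1,3-dimethyl-5-oxocyclopentyl}-2,2-dimethylpentanal
Conditions: Dess–Martin periodinane, CH2Cl2, rt
Reagents that add atoms: none
Why: Dess–Martin oxidation of both alcohols gives the non-enolisable neopentyl aldehyde and returns the ketone without touching C8, C9 or C10.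

Step 10
Reactants: 18 keto aldehyde
Product: 19 cis-fused hydroazulene-5,6-diol (5R,6S,8S,9R,10S)
Conditions: SmI2 (3 equiv), HMPA, THF, high dilution, −78 °C → rt; then H2O
Reagents that add atoms: none
Why: Intramolecular pinacol (ketyl) coupling with SmI2, in which the ketyl formed at the aldehyde adds to the cyclopentanone from the face of C10 that carries the tether (cis ring fusion, C6–OH cis to C20) and samarium bridging of the two oxygens should give the cis diol at C5/C6.

Step 11
Reactants: 19 hydroazulene diol
Product: 20 cis-fused hydroazulene 6-hydroxy 5-mesylate (5R,6S,8S,9R,10S)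
Conditions: MsCl, Et3N, CH2Cl2, −20 °C
Reagents that add atoms: methanesulfonyl chloride, CS(=O)(=O)Cl
Why: Selective sulfonylation of the secondary alcohol, since the tertiary ring-fusion hydroxyl does not react under these conditions; no stereocentre changes.

Step 12
Reactants: 20 hydroxy mesylate
Product: 22 (5R,8S,9R,10S)-12-(dimethylphenylsilyl)-13,14,15,16-tetranorlabdan-6-one, via diethylaluminium alkoxide 21 (not isolated)
Conditions: Et3Al (3 equiv), CH2Cl2, −78 → 0 °C; then H2O
Reagents that add atoms: none
Why: Et3Al turns the tertiary C6 alcohol into alkoxide 21 and activates the mesylate; with the mesylate pseudo-equatorial on the seven-membered ring the ring-fusion bond C6–C10 lies anti-periplanar to C5–OMs, and C10 shifts from C6 to C5 while the alkoxide becomes the C6 ketone. This is the organoaluminium-promoted pinacol-type (semipinacol) rearrangement of a 2-sulfonyloxy alcohol, the reaction type that interconverts decalin and hydroazulene skeletons. No ring is closed by cyclisation: the seven-membered ring C6–C5–C4–C3–C2–C1–C10 contracts to ring A by formation of C5–C10, and the cyclopentane C6–C7–C8–C9–C10 expands to ring B by insertion of C5 between C6 and C10. C10 migrates with retention and C5 is inverted, so the all-cis arrangement of C20, C6–O and C5–OMs in 21 puts H5 anti to C20 (trans-decalin); C8 and C9 are untouched. The step needs migration of C10 rather than C7: the cis-diol geometry excludes epoxide formation, the quaternary C10 is a better migrating group than the C7 methylene, and its shift gives a strain-free trans-decalin whereas a C7 shift would give a bridged bicyclo[4.3.1]decanone. Because C5 is the only stereocentre this saturated ketone can enolise towards (C9 is not acidic here), any cis-fused isomer should equilibrate to the trans ketone.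

Step 13
Reactants: 22 silyl ketone
Product: 24 (5R,8S,9R,10S)-12-hydroxy-13,14,15,16-tetranorlabdan-6-one, via fluorosilane 23 (not isolated)
Conditions: HBF4·OEt2, CH2Cl2, 0 °C → rt; then KF, KHCO3, H2O2 (30% aq.), THF/MeOH, rt
Reagents that add atoms: hydrogen peroxide, OO
Why: Tamao–Fleming oxidation, in which protodesilylation of the phenyl group gives the fluorosilane and peroxide then oxidises the C12–Si bond, while the hindered saturated ketone should stay untouched.

Step 14
Reactants: 24 hydroxy ketone
Product: 27 (5R,9R,10S)-12-hydroxy-13,14,15,16-tetranorlabd-7-en-6-one, via bis-silyl derivative 25 (not isolated), via silyl ether 26 (not isolated)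
Conditions: LDA (2.5 equiv), TMSCl (3 equiv), THF, −78 °C; then Pd(OAc)2 (10 mol%), O2 (1 atm), DMSO, rt; then aq. citric acid
Reagents that add atoms: none
Why: Saegusa–Ito dehydrogenation, in which kinetic deprotonation takes the C7 methylene (C5–H lies between two quaternary carbons) and β-hydride elimination of C8–H gives the C7=C8 enone; C9 is not acidic in the saturated ketone and keeps its configuration, and the alcohol rides through as its TMS ether.

Step 15
Reactants: 27 enone alcohol
Product: 28 (5R,9R,10S)-12-iodo-13,14,15,16-tetranorlabd-7-en-6-one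
Conditions: I2, PPh3, imidazole, CH2Cl2, 0 °C
Reagents that add atoms: iodine, II
Why: Appel-type iodination of the primary alcohol under neutral conditions that do not enolise the enone, so C5 and C9 are safe.

Step 16
Reactants: 29 tert-butyldimethyl(prop-2-yn-1-yloxy)silane
Product: 31 tert-butyl 4-[(tert-butyldimethylsilyl)oxy]but-2-ynoate, via lithium acetylide 30 (not isolated)
Conditions: n-BuLi, THF, −78 °C; then Boc2O, −78 → 0 °C; H2O
Reagents that add atoms: di-tert-butyl dicarbonate, CC(C)(C)OC(=O)OC(=O)OC(C)(C)C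
Why: C-acylation of a lithium acetylide with Boc2O gives the tert-butyl ynoate directly.

Step 17
Reactants: 31 ynoate
Product: 32 tert-butyl (E)-4-[(tert-butyldimethylsilyl)oxy]-3-(trimethylstannyl)but-2-enoate
Conditions: Li[Me3SnCu(SPh)], MeOH (2 equiv), THF, −100 → −78 °C
Reagents that add atoms: lithium (phenylthio)(trimethylstannyl)cuprate, [Li+].C[Sn](C)(C)[Cu-]Sc1ccccc1
Why: Stannylcupration of an ynoate at low temperature with a proton source present gives the kinetic syn adduct (tin and hydrogen cis), which places tin trans to the ester and the CH2O group cis to it.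

Step 18
Reactants: 32 alkenylstannane
Product: 33 tert-butyl (E)-4-[(tert-butyldimethylsilyl)oxy]-3-iodobut-2-enoate
Conditions: I2, CH2Cl2, 0 °C
Reagents that add atoms: iodine, II
Why: Iododestannylation proceeds with retention of alkene geometry.

Step 19
Reactants: 33 silyl ether iodide
Product: 35 tert-butyl (E)-4-acetoxy-3-iodobut-2-enoate, via hydroxy iodide 34 (not isolated)
Conditions: HF·pyridine, pyridine, THF, 0 °C; then Ac2O, DMAP (cat.), 0 °C
Reagents that add atoms: acetic anhydride, CC(=O)OC(C)=O
Why: Fluoride desilylation and immediate acetylation in the same flask leave the γ-hydroxy tert-butyl ester no time to lactonise; the alkene geometry is untouched.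

Step 20
Reactants: 28 iodide; 35 tert-butyl (E)-4-acetoxy-3-iodobut-2-enoate
Product: 37 tert-butyl (5R,9R,10S,13Z)-16-acetoxy-6-oxolabda-7,13-dien-15-oate, via alkylzinc iodide 36 (not isolated)
Conditions: Zn dust, LiCl, THF, 40 °C; then 35, Pd2(dba)3 (2.5 mol%), P(2-furyl)3 (10 mol%), THF/NMP, rt
Reagents that add atoms: none
Why: Negishi coupling, in which zinc insertion tolerates the enone and zerovalent palladium couples the alkylzinc with the alkenyl iodide with retention, placing C12 trans to the ester and so setting 13Z; oxidative addition to C–I should outpace ionisation of the allylic acetate.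

Step 21
Reactants: 37 tert-butyl ester
Product: 38 (5R,9R,10S,13Z)-16-acetoxy-6-oxolabda-7,13-dien-15-oic acid
Conditions: CF3CO2H, CH2Cl2, 0 °C
Reagents that add atoms: none
Why: Acidolysis of the tert-butyl ester by loss of isobutene; the acetate, the enone and the C9 centre should survive brief cold acid.

**Compound list**

1 | dimethyl(phenyl)(vinyl)silane | C=C[Si](C)(C)c1ccccc1 | starting material
2 | (2-bromoethyl)dimethyl(phenyl)silane | BrCC[Si](C)(C)c1ccccc1 | intermediate
3 | methyl isobutyrate | COC(=O)C(C)C | starting material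
4 | acrolein | C=CC=O | starting material
5 | lithium enolate of methyl isobutyrate | [Li]OC(OC)=C(C)C | intermediate
6 | methyl 3-hydroxy-2,2-dimethylpent-4-enoate (racemic) | C=CC(O)C(C)(C)C(=O)OC | intermediate
7 | methyl (E)-5-bromo-2,2-dimethylpent-3-enoate | COC(=O)C(C)(C)/C=C/CBr | intermediate
8 | 2-methylcyclopent-2-en-1-one | CC1=CCCC1=O | starting material
9 | [2-(dimethylphenylsilyl)ethyl]magnesium bromide | Br[Mg]CC[Si](C)(C)c1ccccc1 | intermediate
10 | bromomagnesium enolate of (3S)-3-[2-(dimethylphenylsilyl)ethyl]-2-methylcyclopentanone (C6–O–Mg, C6=C10) | Br[Mg]OC1=C(C)[C@H](CC[Si](C)(C)c2ccccc2)CC1 | intermediate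
11 | methyl (3E)-5-{(1S,2S)-2-[2-(dimethylphenylsilyl)ethyl]-1-methyl-5-oxocyclopentyl}-2,2-dimethylpent-3-enoate (C20 cis to C11) | O=C1CC[C@@H](CC[Si](C)(C)c2ccccc2)[C@]1(C)C/C=C/C(C)(C)C(=O)OC | intermediate
12 | methyl 5-{(1S,2S)-2-[2-(dimethylphenylsilyl)ethyl]-1-methyl-5-oxocyclopentyl}-2,2-dimethylpentanoate | O=C1CC[C@@H](CC[Si](C)(C)c2ccccc2)[C@]1(C)CCCC(C)(C)C(=O)OC | intermediate
13 | trimethylsilyl enol ether of 12 (C6=C7) | C[Si](C)(C)OC1=CC[C@@H](CC[Si](C)(C)c2ccccc2)[C@]1(C)CCCC(C)(C)C(=O)OC | intermediate
14 | methyl 5-{(1S,5R)-5-[2-(dimethylphenylsilyl)ethyl]-1-methyl-2-oxocyclopent-3-en-1-yl}-2,2-dimethylpentanoate | O=C1C=C[C@@H](CC[Si](C)(C)c2ccccc2)[C@]1(C)CCCC(C)(C)C(=O)OC | intermediate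
15 | lithium enolate of 16 (C6=C7) | [Li]OC1=C[C@H](C)[C@@H](CC[Si](C)(C)c2ccccc2)[C@]1(C)CCCC(C)(C)C(=O)OC | intermediate
16 | methyl 5-{(1S,2R,3S)-2-[2-(dimethylphenylsilyl)ethyl]-1,3-dimethyl-5-oxocyclopentyl}-2,2-dimethylpentanoate (C17 trans to C11) | O=C1C[C@H](C)[C@@H](CC[Si](C)(C)c2ccccc2)[C@]1(C)CCCC(C)(C)C(=O)OC | intermediate
17 | 5-{(1S,2R,3S)-2-[2-(dimethylphenylsilyl)ethyl]-5-hydroxy-1,3-dimethylcyclopentyl}-2,2-dimethylpentan-1-ol (both C6 epimers) | OC1C[C@H](C)[C@@H](CC[Si](C)(C)c2ccccc2)[C@]1(C)CCCC(C)(C)CO | intermediate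
18 | 5-{(1S,2R,3S)-2-[2-(dimethylphenylsilyl)ethyl]-1,3-dimethyl-5-oxocyclopentyl}-2,2-dimethylpentanal | O=C1C[C@H](C)[C@@H](CC[Si](C)(C)c2ccccc2)[C@]1(C)CCCC(C)(C)C=O | intermediate
19 | cis-fused hydroazulene diol (5R,6S,8S,9R,10S): seven-membered ring C6(OH)–C5H(OH)–C4(CH3)2–C3H2–C2H2–C1H2–C10(CH3), five-membered ring C6–C7H2–C8H(CH3)–C9H(CH2CH2SiMe2Ph)–C10; C20, 6-OH and 5-OH on one face | O[C@@]12C[C@H](C)[C@@H](CC[Si](C)(C)c3ccccc3)[C@]1(C)CCCC(C)(C)[C@H]2O | intermediate
20 | 5-O-methanesulfonate of 19 | O[C@@]12C[C@H](C)[C@@H](CC[Si](C)(C)c3ccccc3)[C@]1(C)CCCC(C)(C)[C@H]2OS(C)(=O)=O | intermediate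
21 | diethylaluminium 6-alkoxide of 20 | CC[Al](CC)O[C@@]12C[C@H](C)[C@@H](CC[Si](C)(C)c3ccccc3)[C@]1(C)CCCC(C)(C)[C@H]2OS(C)(=O)=O | intermediate
22 | (5R,8S,9R,10S)-12-(dimethylphenylsilyl)-13,14,15,16-tetranorlabdan-6-one (trans-decalin) | C[Si](C)(CC[C@@H]1[C@@H](C)CC(=O)[C@@H]2C(C)(C)CCC[C@@]12C)c1ccccc1 | intermediate
23 | (5R,8S,9R,10S)-12-(fluorodimethylsilyl)-13,14,15,16-tetranorlabdan-6-one | C[Si](C)(F)CC[C@@H]1[C@@H](C)CC(=O)[C@@H]2C(C)(C)CCC[C@@]12C | intermediate
24 | (5R,8S,9R,10S)-12-hydroxy-13,14,15,16-tetranorlabdan-6-one | OCC[C@@H]1[C@@H](C)CC(=O)[C@@H]2C(C)(C)CCC[C@@]12C | intermediate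
25 | 12-O-trimethylsilyl, 6-O-trimethylsilyl enol ether (C6=C7) of 24 | C[Si](C)(C)OCC[C@@H]1[C@@H](C)C=C(O[Si](C)(C)C)[C@@H]2C(C)(C)CCC[C@@]12C | intermediate
26 | 12-O-trimethylsilyl ether of 27 | C[Si](C)(C)OCC[C@@H]1C(C)=CC(=O)[C@@H]2C(C)(C)CCC[C@@]12C | intermediate
27 | (5R,9R,10S)-12-hydroxy-13,14,15,16-tetranorlabd-7-en-6-one | OCC[C@@H]1C(C)=CC(=O)[C@@H]2C(C)(C)CCC[C@@]12C | intermediate
28 | (5R,9R,10S)-12-iodo-13,14,15,16-tetranorlabd-7-en-6-one | ICC[C@@H]1C(C)=CC(=O)[C@@H]2C(C)(C)CCC[C@@]12C | intermediate
29 | tert-butyldimethyl(prop-2-yn-1-yloxy)silane | C#CCO[Si](C)(C)C(C)(C)C | starting material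
30 | lithium acetylide of 29 | [Li]C#CCO[Si](C)(C)C(C)(C)C | intermediate
31 | tert-butyl 4-[(tert-butyldimethylsilyl)oxy]but-2-ynoate | CC(C)(C)OC(=O)C#CCO[Si](C)(C)C(C)(C)C | intermediate
32 | tert-butyl (E)-4-[(tert-butyldimethylsilyl)oxy]-3-(trimethylstannyl)but-2-enoate (tin trans to the ester) | CC(C)(C)OC(=O)/C=C(\CO[Si](C)(C)C(C)(C)C)[Sn](C)(C)C | intermediate
33 | tert-butyl (E)-4-[(tert-butyldimethylsilyl)oxy]-3-iodobut-2-enoate | CC(C)(C)OC(=O)/C=C(\CO[Si](C)(C)C(C)(C)C)I | intermediate
34 | tert-butyl (E)-4-hydroxy-3-iodobut-2-enoate | CC(C)(C)OC(=O)/C=C(\CO)I | intermediate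
35 | tert-butyl (E)-4-acetoxy-3-iodobut-2-enoate (iodine trans to the ester) | CC(C)(C)OC(=O)/C=C(\COC(C)=O)I | intermediate
36 | alkylzinc iodide from 28 (C12–ZnI) | I[Zn]CC[C@@H]1C(C)=CC(=O)[C@@H]2C(C)(C)CCC[C@@]12C | intermediate
37 | tert-butyl (5R,9R,10S,13Z)-16-acetoxy-6-oxolabda-7,13-dien-15-oate | CC(=O)OC/C(=C\C(=O)OC(C)(C)C)CC[C@@H]1C(C)=CC(=O)[C@@H]2C(C)(C)CCC[C@@]12C | intermediate
38 | (5R,9R,10S,13Z)-16-acetoxy-6-oxolabda-7,13-dien-15-oic acid | CC(=O)OC/C(=C\C(=O)O)CC[C@@H]1C(C)=CC(=O)[C@@H]2C(C)(C)CCC[C@@]12C | target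

**Step count and risks**

Total step count: 21. Longest linear sequence: 16 steps (steps 2–15, 20 and 21).

Steps most likely to fail:

Step 10. The seven-membered ring has to close between two hindered carbonyl groups, so ring closure may lose to simple reduction of the aldehyde or to intermolecular coupling. Fallback: keto aldehyde 18 would be closed by McMurry olefination with low-valent titanium (TiCl3(DME)1.5, Zn–Cu, DME, reflux, slow addition) to the bicyclic alkene F1. OsO4/NMO dihydroxylation, expected on the alkene face away from the two pseudo-axial methyl groups, would give the cis diol F2, the C5,C6-bis-epimer of 19. Mesylation as in step 11 would give mesylate F3, and the Et3Al-induced shift of step 12 would then give the cis-fused ketone F4, the C5 epimer of 22. NaOMe in MeOH should equilibrate F4 at C5 (the only acidic stereocentre) to 22, where the route is rejoined.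

Step 12. The reacting conformer may place the mesylate pseudo-axial, so that the C7 bond migrates instead of C6–C10, or elimination may compete. Fallback: diol 19 would be oxidised at the secondary alcohol (SO3·pyridine, DMSO, Et3N) to the α-hydroxy ketone F5. An α-ketol rearrangement under equilibrating conditions (Al(OiPr)3 or KOtBu), the same type as the D-homo rearrangement of ring-fused acyl carbinols, should move C10 from C6 to C5 under thermodynamic control and give the 5-hydroxy-decalin-6-one F6. Reductive removal of the α-hydroxyl with SmI2 in THF/MeOH, followed by equilibration at C5 if needed, returns to 22.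

Step 4. C-alkylation of the hindered magnesium enolate by bromide 7 may be slow, with proton transfer eroding regio- and diastereocontrol. Fallback: starting again from 8 and Grignard reagent 9, the conjugate addition would be quenched with TMSCl and the silyl enol ether F7 isolated. Alcohol 6 would be converted (ClCO2Me, pyridine) into the allylic carbonate F8. A Tsuji allylation of F7 with F8 (Pd2(dba)3, dppe, THF) should attack the less hindered allyl terminus and the enol ether face anti to the C9 substituent, giving 11, where the route is rejoined.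

Further compounds
F1 | step 10 | bicyclo[5.3.0]dec-5(6)-ene from McMurry closure of 18 (C5=C6; 8S,9R,10S) | C[C@H]1CC2=CC(C)(C)CCC[C@@]2(C)[C@@H]1CC[Si](C)(C)c1ccccc1
F2 | step 10 | hydroazulene diol, C5,C6-bis-epimer of 19 (5S,6R,8S,9R,10S; both hydroxyls trans to C20) | O[C@]12C[C@H](C)[C@@H](CC[Si](C)(C)c3ccccc3)[C@]1(C)CCCC(C)(C)[C@@H]2O
F3 | step 10 | 5-O-methanesulfonate of F2 | O[C@]12C[C@H](C)[C@@H](CC[Si](C)(C)c3ccccc3)[C@]1(C)CCCC(C)(C)[C@@H]2OS(C)(=O)=O
F4 | step 10 | (5S,8S,9R,10S)-12-(dimethylphenylsilyl)-13,14,15,16-tetranorlabdan-6-one (cis-fused C5 epimer of 22) | C[Si](C)(CC[C@@H]1[C@@H](C)CC(=O)[C@H]2C(C)(C)CCC[C@@]12C)c1ccccc1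
F5 | step 12 | hydroazulene α-hydroxy ketone (C5 ketone, C6 tertiary alcohol; 6S,8S,9R,10S) | O[C@@]12C[C@H](C)[C@@H](CC[Si](C)(C)c3ccccc3)[C@]1(C)CCCC(C)(C)C2=O
F6 | step 12 | 5-hydroxy-12-(dimethylphenylsilyl)-13,14,15,16-tetranorlabdan-6-one (drawn trans-fused; either C5 epimer converges) | C[Si](C)(CC[C@@H]1[C@@H](C)CC(=O)[C@]2(O)C(C)(C)CCC[C@@]12C)c1ccccc1
F7 | step 4 | trimethylsilyl enol ether of (3S)-3-[2-(dimethylphenylsilyl)ethyl]-2-methylcyclopentanone (C6=C10) | C[Si](C)(C)OC1=C(C)[C@H](CC[Si](C)(C)c2ccccc2)CC1
F8 | step 4 | methyl 3-[(methoxycarbonyl)oxy]-2,2-dimethylpent-4-enoate (racemic) | C=CC(OC(=O)OC)C(C)(C)C(=O)OC
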